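The rate constants were chosen freely; no experiment stands behind them.

Slowness in these flasks can have two sources: the enzyme may lack time, or it may be lost early. Which of these holds is the thing to find out for each flask here.

all flasks: starting material 15 mM; second substrate 0.500 equiv; capture agent 0.300 mM; free enzyme 0.01 mol%; time 1.0 h

|  | temperature |
|---|---|
| summer | 10 °C |
| dawn | 40 °C |
| autumn | −20 °C |

- which flask leads in amount of target, in percent of the starting material charged ("all alike" within 1.5 percentage points) (summer / dawn / autumn / all alike)
- how much target is there at the end, in percent of the starting material charged: summer
- how much target is there at the end, in percent of the starting material charged: dawn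
- how much target is there at the end, in percent of the starting material charged: autumn

    second substrate + free enzyme ⇌ complex B (K1 = 71 /M, k1 = 2.09 × 10⁵ /M/min, Ea1 = 16.0 kJ/mol, ΔH1 = −48.0 kJ/mol)
    capture agent + complex A → trapped intermediate (k2 = 3530 /M/min, Ea2 = 43.0 kJ/mol)
    complex B → free enzyme + second product (k3 = 354 /min, Ea3 = 64.0 kJ/mol)
    free enzyme → unfolded enzyme (k4 = 5.87 × 10⁻⁴ /min, Ea4 = 214 kJ/mol)
    complex A → free enzyme + target (k5 = 3070 /min, Ea5 = 62.0 kJ/mol)
    starting material + free enzyme ⇌ complex A (K6 = 5680 /M, k6 = 23300 /M/s, Ea6 = 35.0 kJ/mol, ΔH6 = −31.0 kJ/mol)
    (constants at 40 °C)

- all constants are for 40 °C and move with temperature by the activation energies and enthalpies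

I start with the main round alone: starting material binds free enzyme to form complex A, and complex A releases target and free enzyme. Binding outruns release in dawn, so each free enzyme stands against 6.32 complex A. Counting the whole enzyme as complex A for now, the round makes, as a fraction of the charge, the loading times the release constant per unit time. In dawn, that pace equals one full charge in 3.26 min. In autumn, the release constant is 10.9 /min, which gives 6.52% in the hour.

Now add the capture agent. The enzyme charge equals 0.500% of it, so its fraction stays near one and can be frozen, which makes trapping pseudo-first-order. Each complex A then either releases target or is trapped, and falling back to starting material returns free enzyme to the round. The ratio of release to trapping gives 2900 turnovers in dawn. At the given loading, that is 29.0% of the charge. This product of loading and ratio is the ceiling, the fraction of the charge that the enzyme turns into target before capture has taken it. The ceiling shrinks on cooling because release has the larger activation energy: it is 13.4% in summer and 5.14% in autumn.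

Next comes the clock. Complex A has a trapping lifetime of 0.944 min in dawn, 5.43 min in summer and 47.3 min in autumn. The hour is longer than the first two, so I put dawn and summer at their ceilings. In autumn, with the whole enzyme still counted as complex A, the hour reaches just 71.9% of the way, which gives 3.69% of target.

Then the rest. Unfolding costs less per round than trapping in dawn, so I drop it. Complex B hands its enzyme back free, so it enters neither term of the ceiling, but it does slow the clock. With both substrates frozen at their charge, each free enzyme in autumn stands against 75.6 complex A and 37.6 complex B. Complex A therefore holds 66.2% of the enzyme still in the round, and my autumn figure drops to 2.92%.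

The forecast names dawn as the leader, with 13.4% in summer, 29% in dawn and 2.9% in autumn. Its grounds: "The 40 °C and 10 °C flasks therefore run until the enzyme is dead and sit at that ceiling, whereas at −20 °C only a bit over half the enzyme is trapped within the hour, so that flask is also limited by time."

The simulation puts dawn ahead, with 13.4% of target in summer, 29.1% in dawn and 2.91% in autumn. Autumn, left for 10.0 h, holds 5.15% of target, against its ceiling of 5.14%. Scaling dawn's ceiling by the loading gives 11.6% for the neighbour of dawn charged with 0.004 mol% of free enzyme, and that flask ends with 11.6% of target.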